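The methylene bridge is disconnected from C6 of the acetylfilicinic acid (cyclohexadienone) ring. The bridge carbon sits on C6 of the chromene's benzene ring, flanked by the C5 and C7 hydroxyls, so it is a latent ortho-quinone methide. C6 of the dienone ring is the only C–H of an enolised β-triketone. In one operation, heating the 6-(dimethylaminomethyl)chromene Mannich base with acetylfilicinic acid expels dimethylamine, and the quinone methide formed is captured at that carbon, joining both fully elaborated, unprotected halves. Beforehand, a MOM group on the para oxygen forces chromene closure onto the oxygen ortho to the acetyl group.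

Key step: step 6

Remark: the target is drawn as one enol tautomer of a β-triketone, and 9, 11 and the related dienones are written in the same tautomeric form. The target has no stereocentre and no stereogenic double bond, so no stereocontrol is needed.

Step 1
Reactants: 1 2,4,6-trihydroxyacetophenone
Product: 2 1-[2,6-dihydroxy-4-(methoxymethoxy)phenyl]ethan-1-one
Conditions: MOMCl (1.05 equiv), K2CO3 (1.1 equiv), acetone, 0 °C → rt
Reagents that add atoms: chloromethyl methyl ether (MOMCl), COCCl
Why: Williamson-type O-alkylation (MOM protection): the 4-OH, para to the acetyl group and not hydrogen-bonded to it, is the most acidic and most accessible hydroxyl, so one equivalent of MOMCl should protect it selectively and leave the symmetrical 2,6-diol.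

Step 2
Reactants: 2 1-[2,6-dihydroxy-4-(methoxymethoxy)phenyl]ethan-1-one; 3 3-methylbut-2-enal (prenal)
Product: 5 1-[7-hydroxy-5-(methoxymethoxy)-2,2-dimethyl-2H-chromen-8-yl]ethan-1-one, via 1-oxatriene dienone 4 (not isolated)
Conditions: 3 (1.2 equiv), ethylenediamine diacetate (10–20 mol%), toluene, reflux
Reagents that add atoms: none
Why: Amine-catalysed Knoevenagel-type condensation of the enal at C3 of the ring (via its iminium ion) gives dienone 4, which closes by oxa-6π electrocyclisation (formal [3+3] chromene annulation); because the para oxygen is capped, only the oxygen ortho to the acetyl group can close, which fixes the acetyl group at C8 of the chromene.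

Step 3
Reactants: 5 1-[7-hydroxy-5-(methoxymethoxy)-2,2-dimethyl-2H-chromen-8-yl]ethan-1-one
Product: 6 1-(5,7-dihydroxy-2,2-dimethyl-2H-chromen-8-yl)ethan-1-one
Conditions: 3 M HCl (aq), MeOH, 50 °C
Reagents that add atoms: none
Why: Acid-catalysed transacetalisation of the MOM ether to methanol; the aryl ketone and the 2,2-dimethylchromene double bond should tolerate dilute HCl in methanol at mild temperature.

Step 4
Reactants: 6 1-(5,7-dihydroxy-2,2-dimethyl-2H-chromen-8-yl)ethan-1-one
Product: 7 1-{6-[(dimethylamino)methyl]-5,7-dihydroxy-2,2-dimethyl-2H-chromen-8-yl}ethan-1-one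
Conditions: CH2(NMe2)2 (1.1 equiv), CH2Cl2, 0 °C → rt
Reagents that add atoms: bis(dimethylamino)methane, CN(C)CN(C)C
Why: Phenol Mannich reaction: the acidic phenol ionises the aminal to the N,N-dimethylmethyleneiminium ion, which substitutes C6, the only unsubstituted carbon of the benzene ring and activated by both flanking hydroxyls.

Step 5
Reactants: 1 2,4,6-trihydroxyacetophenone
Product: 9 acetylfilicinic acid (2-acetyl-3,5-dihydroxy-4,4-dimethylcyclohexa-2,5-dien-1-one), via mono-C-methyl phloroacetophenone 8 (not isolated)
Conditions: MeI (2.2 equiv), NaOMe (3.0 equiv), MeOH, 0 °C → rt; HCl work-up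
Reagents that add atoms: iodomethane, CI
Why: Dearomative double C-methylation of the phloroglucinol polyanion (gem-dimethylation): after the first C-methylation to 8 the methyl-bearing carbon is the most nucleophilic ring position, so the second methyl group should enter at the same carbon and give the cross-conjugated β-triketone 9, which is separated from under- and over-methylated congeners.

Step 6
Reactants: 7 1-{6-[(dimethylamino)methyl]-5,7-dihydroxy-2,2-dimethyl-2H-chromen-8-yl}ethan-1-one; 9 acetylfilicinic acid
Product: 11 2-acetyl-6-[(8-acetyl-5,7-dihydroxy-2,2-dimethyl-2H-chromen-6-yl)methyl]-3,5-dihydroxy-4,4-dimethylcyclohexa-2,5-dien-1-one, via ortho-quinone methide 10 (not isolated)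
Conditions: 9 (1.5 equiv), 1,4-dioxane, 95 °C, Ar; 1 M HCl wash
Reagents that add atoms: none
Why: The acidic triketone 9 protonates the benzylic amine of 7 and the flanking phenol(ate) pushes out dimethylamine in a retro-Mannich-type 1,4-elimination, giving ortho-quinone methide 10, whose exocyclic CH2 is then attacked by C6 of the enol(ate) of 9 in a Michael addition that restores the aromatic ring. The closest known reaction type is the thermal coupling of phenolic Mannich bases with 1,3-dicarbonyl C–H acids via ortho-quinone methides, the classical entry to methylene-bridged acylphloroglucinol dimers. No ring is closed and no stereocentre is formed, so there is no closure mode or stereocontrol element to assign. The step needs crossed C-alkylation instead of O-alkylation or self-capture of 10: C6 of 9 is its only ring C–H and the soft terminus of the triketone anion, O-adducts (including a [4+2] chroman ketal) should revert to 10 and funnel to the aromatised C-adduct, and 7 itself has no free aromatic carbon. An excess of 9 and the lowest temperature that releases the amine should suppress scrambling of the bridge.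

Compound list
1 | 2,4,6-trihydroxyacetophenone | CC(=O)c1c(O)cc(O)cc1O | starting material
2 | 1-[2,6-dihydroxy-4-(methoxymethoxy)phenyl]ethan-1-one | CC(=O)c1c(O)cc(OCOC)cc1O | intermediate
3 | 3-methylbut-2-enal (prenal) | CC(C)=CC=O | starting material
4 | (6Z)-2-acetyl-3-hydroxy-5-(methoxymethoxy)-6-(3-methylbut-2-en-1-ylidene)cyclohexa-2,4-dien-1-one | CC(=O)C1=C(O)C=C(OCOC)/C(=C/C=C(C)C)C1=O | intermediate
5 | 1-[7-hydroxy-5-(methoxymethoxy)-2,2-dimethyl-2H-chromen-8-yl]ethan-1-one | CC(=O)c1c(O)cc(OCOC)c2c1OC(C)(C)C=C2 | intermediate
6 | 1-(5,7-dihydroxy-2,2-dimethyl-2H-chromen-8-yl)ethan-1-one | CC(=O)c1c(O)cc(O)c2c1OC(C)(C)C=C2 | intermediate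
7 | 1-{6-[(dimethylamino)methyl]-5,7-dihydroxy-2,2-dimethyl-2H-chromen-8-yl}ethan-1-one | CC(=O)c1c(O)c(CN(C)C)c(O)c2c1OC(C)(C)C=C2 | intermediate
8 | 1-(2,4,6-trihydroxy-3-methylphenyl)ethan-1-one | CC(=O)c1c(O)cc(O)c(C)c1O | intermediate
9 | acetylfilicinic acid, 2-acetyl-3,5-dihydroxy-4,4-dimethylcyclohexa-2,5-dien-1-one | CC(=O)C1=C(O)C(C)(C)C(O)=CC1=O | intermediate
10 | 8-acetyl-5-hydroxy-2,2-dimethyl-6-methylidene-2H-chromen-7(6H)-one (ortho-quinone methide) | CC(=O)C1=C2OC(C)(C)C=CC2=C(O)C(=C)C1=O | intermediate
11 | 2-acetyl-6-[(8-acetyl-5,7-dihydroxy-2,2-dimethyl-2H-chromen-6-yl)methyl]-3,5-dihydroxy-4,4-dimethylcyclohexa-2,5-dien-1-one | CC(=O)C1=C(O)C(C)(C)C(O)=C(Cc2c(O)c3c(c(C(C)=O)c2O)OC(C)(C)C=C3)C1=O | target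

Total step count: 6.
Longest linear sequence: 5 steps (steps 1, 2, 3, 4 and 6 from compound 1); step 5 is a one-step branch from the same starting material.

Steps most likely to fail

Step 6. At the temperature needed for amine loss the methylene bridge of the product may itself fragment and recombine (retro-Michael), scrambling the halves into symmetrical dimers, and the quinone methide may be consumed by self-capture or by cycloaddition to the chromene double bond. The fallback makes the same bond as a C=C bond at room temperature and reduces it in the same flask. It sets out from 6 (with 9 as partner) and comes back at 11. Vilsmeier–Haack formylation of 6 (POCl3, DMF, EtOAc, 0 °C → rt, then aqueous NaOAc) at the only free ring carbon should give 8-acetyl-5,7-dihydroxy-2,2-dimethyl-2H-chromene-6-carbaldehyde F1. Three-component reductive alkylation of 9 with F1 (L-proline cat., Hantzsch ester, CH2Cl2, rt) should proceed through the Knoevenagel adduct 2-acetyl-6-[(8-acetyl-5,7-dihydroxy-2,2-dimethyl-2H-chromen-6-yl)methylidene]-3-hydroxy-4,4-dimethylcyclohex-2-ene-1,5-dione F2 (E/Z mixture, not isolated). Conjugate hydride transfer then reduces only this electron-poor alkene, leaving the chromene double bond, and gives 11.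

Step 2. The chelated, MOM-bearing dihydroxyketone may condense sluggishly, a second annulation may occur at the remaining ring carbon, and the acetal may erode on prolonged heating. The fallback replaces the enal condensation by a propargyl ether rearrangement; it sets out from 2 and comes back at 5. Copper-catalysed O-alkylation of one of the two equivalent hydroxyls of 2 (3-chloro-3-methylbut-1-yne, DBU, CuCl2 cat., MeCN, 0 °C → rt) should give 1-{2-hydroxy-4-(methoxymethoxy)-6-[(2-methylbut-3-yn-2-yl)oxy]phenyl}ethan-1-one F3. Heating F3 in xylene at 140 °C should trigger an aromatic propargyl Claisen rearrangement to the only free ortho carbon, giving 1-[2,6-dihydroxy-4-(methoxymethoxy)-3-(3-methylbuta-1,2-dien-1-yl)phenyl]ethan-1-one F4 (not isolated). A 1,5-hydrogen shift then leads to dienone 4 and oxa-6π closure to 5, with the same regiochemical outcome because the ether oxygen is the one ortho to the acetyl group.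

Step 5. C-Methylation may be unselective, with under-methylation, a third methyl group at the second ring carbon and O-methylation all competing. The fallback blocks the second ring carbon before methylation; it sets out from 1 and comes back at 9.
- Friedel–Crafts C-acetylation of 1 (Ac2O, BF3·OEt2, 80 °C) should give 2,4-diacetylphloroglucinol F5.
- Methylation of F5 (MeI, NaOMe, MeOH) can place both methyl groups only on the single non-acylated ring carbon, giving 2,4-diacetyl-3,5-dihydroxy-6,6-dimethylcyclohexa-2,4-dien-1-one F6.
- Hot aqueous H2SO4 should remove both acetyl groups by retro-acylation, giving filicinic acid (3,5-dihydroxy-4,4-dimethylcyclohexa-2,5-dien-1-one) F7.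
- A single C-acetylation of F7 (Ac2O, BF3·OEt2) should stop at 9, because the first acyl group deactivates the ring.

Further compounds
F1 | step 6 | 8-acetyl-5,7-dihydroxy-2,2-dimethyl-2H-chromene-6-carbaldehyde | CC(=O)c1c(O)c(C=O)c(O)c2c1OC(C)(C)C=C2
F2 | step 6 | 2-acetyl-6-[(8-acetyl-5,7-dihydroxy-2,2-dimethyl-2H-chromen-6-yl)methylidene]-3-hydroxy-4,4-dimethylcyclohex-2-ene-1,5-dione (E/Z mixture, not isolated) | CC(=O)C1=C(O)C(C)(C)C(=O)C(=Cc2c(O)c3c(c(C(C)=O)c2O)OC(C)(C)C=C3)C1=O
F3 | step 2 | 1-{2-hydroxy-4-(methoxymethoxy)-6-[(2-methylbut-3-yn-2-yl)oxy]phenyl}ethan-1-one | CC(=O)c1c(O)cc(OCOC)cc1OC(C)(C)C#C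
F4 | step 2 | 1-[2,6-dihydroxy-4-(methoxymethoxy)-3-(3-methylbuta-1,2-dien-1-yl)phenyl]ethan-1-one (not isolated) | CC(=O)c1c(O)cc(OCOC)c(C=C=C(C)C)c1O
F5 | step 5 | 2,4-diacetylphloroglucinol, 1,1'-(2,4,6-trihydroxy-1,3-phenylene)bis(ethan-1-one) | CC(=O)c1c(O)cc(O)c(C(C)=O)c1O
F6 | step 5 | 2,4-diacetyl-3,5-dihydroxy-6,6-dimethylcyclohexa-2,4-dien-1-one | CC(=O)C1=C(O)C(C(C)=O)=C(O)C(C)(C)C1=O
F7 | step 5 | filicinic acid, 3,5-dihydroxy-4,4-dimethylcyclohexa-2,5-dien-1-one | CC1(C)C(O)=CC(=O)C=C1O
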